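The target in the red run stands at 58.6% beside 42.2% of side product after 8.00 min. Two chemists dispute whether that split also holds in the first seconds of a new flask.

| flask | starting material | reagent | free catalyst | second catalyst | remark | time |
|---|---|---|---|---|---|---|
| red | 0.12 M | 0.70 equiv | 0.25 mol% | 2.5 mol% | run made earlier |  |
| ochre | 0.12 M | 0.70 equiv | 0.38 mol% | 2.5 mol% | run made earlier |  |
| green | 0.24 M | 0.70 equiv | 0.5 mol% | 2.5 mol% | run made earlier |  |
| flask | 0.12 M | 0.700 equiv | 0.5 mol% | 2.5 mol% |  | 12 min |

| run | time / min | target / % | side product / % |
|---|---|---|---|
| red | 0.500 | 36.1 | 18.2 |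
| red | 1.00 | 52.0 | 32.6 |
| red | 2.00 | 57.0 | 40.7 |
| red | 4.00 | 58.6 | 42.1 |
| red | 8.00 | 58.6 | 42.2 |
| ochre | 0.500 | 41.4 | 23.9 |
| ochre | 1.00 | 54.4 | 36.7 |
| ochre | 2.00 | 57.6 | 42.1 |
| ochre | 4.00 | 56.1 | 41.4 |
| ochre | 8.00 | 57.9 | 41.9 |
| green | 0.500 | 65.0 | 22.4 |
| green | 1.00 | 67.5 | 28.3 |
| green | 2.00 | 69.4 | 31.3 |
| green | 4.00 | 68.6 | 31.3 |
| green | 8.00 | 67.8 | 31.4 |

(standard deviation of a reading: 0.5 percentage points)

* ratio of target to side product at 2.0 s
* ratio of target to side product at 12 min
* which of target and side product there is more of at 12 min

The first chemist holds that the split is fixed. Red and ochre end at ratios of 1.39 and 1.38, although ochre carries more free catalyst, so he expects about the same ratio at 2.0 s as at 12 min.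

The second chemist counts turnovers. Suppose, at the 0.12 M of red and ochre, each target takes one reagent and each side product takes none. Reagent left, per starting material charged, is then 0.7 minus the target, and the running ratio follows [reagent]. The running ratio, target formed per side product formed at a given moment, equals the reagent left times a split constant, a selectivity factor: target made per side product for each equivalent of reagent left. Summed over a run, this constant is the logarithm of reagent charged over reagent left, divided by the side-product fraction. The final readings give 4.30 in red and 4.19 in ochre, with a mean of 4.24.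

For side product in red after 0.500 min, the count gives 17.1%, the fixed split gives 26.0%, and the reading is 18.2%. In ochre the same figures are 21.1%, 30.0% and 23.9%. So I side with the count: in the flask the ratio of target to side product starts at 0.7 times the constant, 2.97, and ends near the plateau readings of red and ochre.

The forecast takes the same side, on the ground that “The running ratio falls as reagent is used”. It gives 2.9 at 2.0 s and 1.35 at 12 min, with target ahead. My 2.97 is a ratio for the very start, and it stands above the forecast's 2.9.

The flask gives 2.93 at 2.0 s and 1.33 at 12 min, with target ahead.

    reagent + catalyst intermediate → second catalyst + target (k = 43.0 M⁻¹ s⁻¹)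
    second catalyst + open intermediate ⇌ catalyst intermediate (K = 14.0 M⁻¹, k = 760 M⁻¹ s⁻¹)
    open intermediate → side product (k = 0.0340 s⁻¹)
    2 second catalyst ⇌ resting dimer (K = 58.0 M⁻¹, k = 130 M⁻¹ s⁻¹)
    starting material + free catalyst → free catalyst + open intermediate (k = 150 M⁻¹ s⁻¹)

At 12.0 min the flask holds 57.1% target, 42.9% side product and 18.5% of its reagent. The split constant, put on that target, gives 39.9% of side product, less than the flask holds.

In the neighbour with 1.80 equiv of reagent, the carried constant gives a starting ratio of 7.63. The computed ratios are 7.01 at 2.0 s and 5.25 at 12 min. The fixed split stands nearer in this reagent-rich neighbour than in the flask: between those two times the neighbour's ratio falls by a quarter, against 54.6% in the flask.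

The numbers in the tables are calculated from invented constants, noise included.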